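**Retrosynthetic overview**

1. Locants (briarane numbering): C1 quaternary ring-fusion carbon, C2 isovalerate carbinol, C5 tertiary carbinol, C6=C7 enol-lactone alkene, C8/C17/C19 butenolide β-carbon/α-carbon/carbonyl, C10 ring-fusion CH, C11=C12 alkene of ring A, C14 acetate carbinol. The target is reached from its C2,C5-bis-silyl ether by desilylation and acylation of the C2 hydroxyl.
2. Key disconnection: the butenolide is cut at O–C7 and C17=C8, giving a ten-membered 2-iodoenone and 2-(diethoxyphosphoryl)propanoic acid. The enabling feature is the vicinal pair C7 (sp2 C–I) and C8 (ketone) inside the ten-membered ring, a 1,2-bis-electrophile matching the O/C bis-nucleophile of the acid, with the C6=C7 alkene, its geometry and the final oxidation level already in place.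
3. The iodoenone comes from a ten-membered ynone (syn hydrostannation, iodination); the ten-membered ring is closed at C7–C8 by Nozaki–Hiyama–Kishi addition of an iodoalkyne to an aldehyde.
4. Ring A, C14 and the control of C1, C2 and C10 come from (S)-carvone: aldol (C1–C2, sets C2), methylation (C1), Criegee rearrangement (isopropenyl becomes the C14 acetate), Wharton transposition and Claisen rearrangement (C10, C9, C8).
5. C2–C7 with the C5 carbinol come from geraniol by Sharpless epoxidation. Ring order: ring A (present in carvone), then the ten-membered ring (step 15), then the butenolide (step 18).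

Key step: step 18

Remark: the SMILES is read as the (1S,2S,5S,10S,14S) isomer with the C6=C7 alkene E (ring oxygen trans to C5, C5 cis to C8); geraniol, (S)-(+)-carvone and 2-(diethoxyphosphoryl)propanoic acid are taken as commercial.

**Route**

Step 1
Reactants: 1 geraniol
Product: 2 (2S,3S)-2,3-epoxygeraniol
Conditions: Ti(OiPr)4 (cat.), L-(+)-diethyl tartrate (cat.), t-BuOOH, 4 Å MS, CH2Cl2, −20 °C
Reagents that add atoms: tert-butyl hydroperoxide, CC(C)(C)OO
Why: Sharpless asymmetric epoxidation of an allylic alcohol, in which the L-(+)-tartrate/titanium catalyst delivers oxygen to one enantioface and so sets the (2S,3S)-epoxide whose tertiary C–O carbon becomes C5 of the target.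

Step 2
Reactants: 2 (2S,3S)-2,3-epoxygeraniol
Product: 3 (2R,3S)-2-(chloromethyl)-3-methyl-3-(4-methylpent-3-en-1-yl)oxirane
Conditions: PPh3, CCl4, NaHCO3, reflux
Reagents that add atoms: carbon tetrachloride, ClC(Cl)(Cl)Cl
Why: Appel chlorination of the primary alcohol under neutral conditions leaves the epoxide and both stereocentres untouched.

Step 3
Reactants: 3 epoxy chloride
Product: 5 (S)-3,7-dimethyl-1-(triisopropylsilyl)oct-6-en-1-yn-3-ol, via dilithium alkoxide acetylide 4 (not isolated)
Conditions: n-BuLi (3.1 equiv), THF, −40 °C; then iPr3SiCl, 0 °C to rt; H2O work-up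
Reagents that add atoms: chlorotriisopropylsilane, CC(C)[Si](Cl)(C(C)C)C(C)C
Why: base-induced double elimination of a 2,3-epoxy chloride (epoxide opening to the chloroalkene alkoxide, then dehydrochlorination) gives the tertiary propargylic alkoxide with the C–O stereocentre untouched, and the hindered silyl chloride reacts only at the acetylide carbon (C-silylation of a lithium acetylide).

Step 4
Reactants: 5 tertiary propargylic alcohol
Product: 6 triethylsilyl ether of 5
Conditions: Et3SiOTf, 2,6-lutidine, CH2Cl2, −78 to 0 °C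
Reagents that add atoms: triethylsilyl trifluoromethanesulfonate, CC[Si](CC)(CC)OS(=O)(=O)C(F)(F)F
Why: silylation of the tertiary alcohol with the silyl triflate (alcohol protection) masks the C5 oxygen for the enolate steps.

Step 5
Reactants: 6 silyl ether
Product: 8 (S)-4-methyl-4-(triethylsilyloxy)-6-(triisopropylsilyl)hex-5-ynal, via ozonide 7 (not isolated)
Conditions: O3 (1 equiv), CH2Cl2, −78 °C; then PPh3, −78 °C to rt
Reagents that add atoms: ozone, [O-][O+]=O
Why: ozonolysis with reductive work-up cleaves the electron-rich trisubstituted alkene much faster than the silylated alkyne and releases the C2 aldehyde.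

Step 6
Reactants: 9 (S)-(+)-carvone; 8 aldehyde
Product: 11 anti-aldol adduct (new C1–C2 bond; C2 chain trans to the isopropenyl group; C2 carbinol S), via lithium enolate 10 (not isolated)
Conditions: LiN(iPr)2, THF, −78 °C; then 8, −78 °C; AcOH quench at −78 °C
Reagents that add atoms: none
Why: kinetic deprotonation gives the cross-conjugated (E)-enolate, which undergoes an aldol addition on the face opposite the isopropenyl group through a closed chair transition state, so the anti adduct with the (S)-configured C2 carbinol is expected.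

Step 7
Reactants: 11 aldol adduct
Product: 12 C2 tert-butyldimethylsilyl ether of 11
Conditions: t-BuMe2SiOTf, 2,6-lutidine, CH2Cl2, −78 to 0 °C
Reagents that add atoms: tert-butyldimethylsilyl trifluoromethanesulfonate, CC(C)(C)[Si](C)(C)OS(=O)(=O)C(F)(F)F
Why: silyl ether formation (alcohol protection) prevents retro-aldol cleavage and leaves a single acidic position for step 8.

Step 8
Reactants: 12 silyl ether
Product: 14 C1-methylated ketone (C1 quaternary; methyl trans to the isopropenyl group), via lithium enolate 13 (not isolated)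
Conditions: LiN(iPr)2, THF, −78 to −40 °C; then MeI, DMPU, −78 to −20 °C
Reagents that add atoms: iodomethane, CI
Why: enolate alkylation in which iodomethane attacks the tetrasubstituted lithium enolate on the face opposite the neighbouring pseudoaxial isopropenyl group, which makes C1 quaternary with methyl trans to the isopropenyl group and the C2 chain cis to it.

Step 9
Reactants: 14 enone
Product: 15 11,12-epoxy ketone (epoxide cis to the C1 methyl group)
Conditions: 30% H2O2, NaOH (cat.), MeOH, 0 °C
Reagents that add atoms: hydrogen peroxide, OO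
Why: nucleophilic (Weitz–Scheffer) epoxidation of the enone, in which hydroperoxide adds to C12 anti to the C14 isopropenyl group so that the epoxide lies on the face of the C1 methyl group.

Step 10
Reactants: 15 epoxy ketone
Product: 18 C14 acetate, via methoxy hydroperoxide 16 (not isolated), via peroxyacetate 17 (not isolated)
Conditions: O3, CH2Cl2/MeOH, −78 °C; then Ac2O, Et3N, DMAP (cat.), CH2Cl2, 0 to 40 °C
Reagents that add atoms: ozone, [O-][O+]=O
Why: ozonolysis of the isopropenyl group in methanol followed by Criegee rearrangement of the peroxyacetate, in which C14 migrates from carbon to oxygen with retention, converts C(CH3)=CH2 into O–C(=O)CH3 (acetyl carbons from the isopropenyl group) and makes the carvone stereocentre the C14 acetate.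

Step 11
Reactants: 18 epoxy ketone acetate
Product: 20 allylic alcohol (C10=C11; C12 hydroxyl cis to the C1 methyl group), via epoxy hydrazone 19 (not isolated)
Conditions: N2H4·H2O, AcOH (cat.), MeOH, 0 °C to rt
Reagents that add atoms: none
Why: Wharton transposition, in which the epoxy hydrazone opens at C11–O with loss of N2, moves the alkene to C10=C11 and keeps the C12–O bond, so the C12 hydroxyl stays on the face of the C1 methyl group.

Step 12
Reactants: 20 allylic alcohol
Product: 21 C12 vinyl ether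
Conditions: Pd(OCOCF3)2 (5 mol %), 4,7-diphenyl-1,10-phenanthroline, butyl vinyl ether, Et3N, 75 °C
Reagents that add atoms: butyl vinyl ether, C=COCCCC
Why: palladium-catalysed transfer vinylation (vinyl ether exchange) of the secondary allylic alcohol touches no stereocentre.

Step 13
Reactants: 21 allyl vinyl ether
Product: 22 aldehyde (C10 bears CH2CHO cis to the C1 methyl group; C11=C12)
Conditions: toluene, BHT, trace Et3N, sealed tube, 150 °C
Reagents that add atoms: none
Why: Claisen rearrangement ([3,3]-sigmatropic) forms the C10–C9 bond suprafacially on the face that carried the C12–O bond, which sets C10 with its side chain cis to the C1 methyl group, restores the C11=C12 alkene and delivers C8 as an aldehyde.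

Step 14
Reactants: 22 silylalkyne aldehyde
Product: 23 iodoalkyne aldehyde
Conditions: AgF, N-iodosuccinimide, MeCN, rt, dark
Reagents that add atoms: N-iodosuccinimide, O=C1CCC(=O)N1I
Why: silver-mediated desilylative iodination through the silver acetylide (halodesilylation) exchanges the alkyne silyl group for iodine without touching the aldehyde, the acetate or the silyl ethers.

Step 15
Reactants: 23 iodoalkyne aldehyde
Product: 25 ten-membered propargylic alcohol (C8 carbinol as both epimers), via alkynylchromium dichloride 24 (not isolated)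
Conditions: CrCl2 (6 equiv), NiCl2 (1 mol %), THF, rt, slow addition to 2 mM
Reagents that add atoms: none
Why: intramolecular Nozaki–Hiyama–Kishi addition, in which the alkynyl trivalent-chromium species adds chemoselectively to the aldehyde and closes the ten-membered ring at C7–C8 under high dilution, the new C8 carbinol being formed without control because it is oxidised in step 16.

Step 16
Reactants: 25 propargylic alcohol
Product: 26 ten-membered ynone
Conditions: Dess–Martin periodinane, NaHCO3, CH2Cl2, 0 °C to rt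
Reagents that add atoms: none
Why: Dess–Martin oxidation of the propargylic alcohol gives the conjugated ynone and removes the uncontrolled C8 centre.

Step 17
Reactants: 26 ynone
Product: 28 ten-membered 2-iodoenone (iodine on C7; C5 and C8 cis), via stannyl enone 27 (not isolated)
Conditions: Bu3SnH (slow addition), PdCl2(PPh3)2 (2 mol %), THF, 0 °C; then I2, CH2Cl2, 0 °C
Reagents that add atoms: iodine, II
Why: palladium-catalysed hydrostannation of the ynone is a syn addition that puts tin on C7 (α to the carbonyl) and hydrogen on C6, so C5 and C8 end cis on the new alkene, and iododestannylation then replaces tin by iodine with retention.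

Step 18
Reactants: 28 2-iodoenone; 29 2-(diethoxyphosphoryl)propanoic acid
Product: 31 bis-silyl ether of the dienyl butenolide, via enol ester phosphonate 30 (not isolated)
Conditions: CuI (20 mol %), 3,4,7,8-tetramethyl-1,10-phenanthroline (40 mol %), Cs2CO3 (3 equiv), 4 Å MS, toluene, 80 °C
Reagents that add atoms: none
Why: Proposed new method: the caesium carboxylate of 29 is joined to C7 of the alkenyl iodide by a monovalent-copper/phenanthroline-catalysed Ullmann-type C–O coupling (oxidative addition of C7–I to the copper carboxylate, C–O reductive elimination with retention of alkene geometry) to give enol ester 30, whose phosphonate is deprotonated by Cs2CO3 and attacks the neighbouring C8 ketone (intramolecular Horner–Wadsworth–Emmons), so the O–C7 and C17=C8 bonds form in one flask. The closest known reaction types are the copper-catalysed coupling of alkenyl halides with carboxylic acids and of 2-iodoenones with amides, and the one-pot carboxylate alkylation/intramolecular Horner–Wadsworth–Emmons sequence that turns α-halo ketones and phosphonoacetic acids into butenolides. The butenolide is the only ring closed, and it closes by 5-exo-trig addition of the phosphonate carbanion to the C8 carbonyl followed by syn-elimination of diethyl phosphate. No stereocentre is created: the C6=C7 geometry (ring oxygen cis to H, C5 cis to C8) is inherited from 28 because the coupling is retentive, and the C8=C17 alkene is fixed by the five-membered ring. The step needs O-vinylation at C7 to beat conjugate addition at C6 and olefination at C8 only; the quaternary silyloxy-bearing C5 shields C6, C8 is the only ketone within reach of the tethered phosphonate, and the acetate and silyl ethers are inert to Cs2CO3 in toluene.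

Step 19
Reactants: 31 bis-silyl ether
Product: 32 C2,C5-diol
Conditions: HF·pyridine, pyridine, THF, 0 °C to rt
Reagents that add atoms: none
Why: fluoride-induced cleavage of both silyl ethers (desilylation) under buffered conditions leaves the acetate, the enol lactone and the tertiary allylic alcohol intact.

Step 20
Reactants: 32 diol
Product: 33 CNP0208239.1 (target)
Conditions: (iPrCH2CO)2O, DMAP, Et3N, CH2Cl2, 0 °C to rt
Reagents that add atoms: 3-methylbutanoic anhydride, CC(C)CC(=O)OC(=O)CC(C)C
Why: DMAP-catalysed acylation (esterification) is selective for the secondary C2 hydroxyl because the tertiary allylic C5 hydroxyl does not acylate under these conditions.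

**Compound list**

1 | geraniol, (2E)-3,7-dimethylocta-2,6-dien-1-ol | CC(C)=CCC/C(C)=C/CO | starting material
2 | (2S,3S)-2,3-epoxygeraniol | OC[C@@H]1O[C@@]1(C)CCC=C(C)C | intermediate
3 | (2R,3S)-2-(chloromethyl)-3-methyl-3-(4-methylpent-3-en-1-yl)oxirane | ClC[C@@H]1O[C@@]1(C)CCC=C(C)C | intermediate
4 | dilithium salt (alkoxide and acetylide) of (S)-3,7-dimethyloct-6-en-1-yn-3-ol | [Li+].[Li+].CC(C)=CCC[C@](C)([O-])C#[C-] | intermediate
5 | (S)-3,7-dimethyl-1-(triisopropylsilyl)oct-6-en-1-yn-3-ol | CC(C)=CCC[C@](C)(O)C#C[Si](C(C)C)(C(C)C)C(C)C | intermediate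
6 | triethylsilyl ether of 5 | CC(C)=CCC[C@](C)(O[Si](CC)(CC)CC)C#C[Si](C(C)C)(C(C)C)C(C)C | intermediate
7 | ozonide (1,2,4-trioxolane) of the trisubstituted alkene of 6 | CC1(C)OOC(CC[C@](C)(O[Si](CC)(CC)CC)C#C[Si](C(C)C)(C(C)C)C(C)C)O1 | intermediate
8 | (S)-4-methyl-4-(triethylsilyloxy)-6-(triisopropylsilyl)hex-5-ynal (C2 aldehyde, C5 carbinol, C6≡C7) | O=CCC[C@](C)(O[Si](CC)(CC)CC)C#C[Si](C(C)C)(C(C)C)C(C)C | intermediate
9 | (S)-(+)-carvone (ring carbons 1 to 6 become C10, C11, C12, C13, C14, C1) | CC(=C)[C@H]1CC=C(C)C(=O)C1 | starting material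
10 | lithium cross-conjugated enolate of 9 (C1=C10 enolate) | [Li+].CC(=C)[C@H]1CC=C(C)C([O-])=C1 | intermediate
11 | anti-aldol adduct, (5S,6S)-6-[(1S,4S)-1-hydroxy-4-methyl-4-(triethylsilyloxy)-6-(triisopropylsilyl)hex-5-yn-1-yl]-2-methyl-5-(prop-1-en-2-yl)cyclohex-2-en-1-one | CC(=C)[C@H]1CC=C(C)C(=O)[C@@H]1[C@@H](O)CC[C@](C)(O[Si](CC)(CC)CC)C#C[Si](C(C)C)(C(C)C)C(C)C | intermediate
12 | C2 tert-butyldimethylsilyl ether of 11 | CC(=C)[C@H]1CC=C(C)C(=O)[C@@H]1[C@@H](O[Si](C)(C)C(C)(C)C)CC[C@](C)(O[Si](CC)(CC)CC)C#C[Si](C(C)C)(C(C)C)C(C)C | intermediate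
13 | lithium enolate of 12 (C1=C10) | [Li+].CC(=C)[C@H]1CC=C(C)C([O-])=C1[C@@H](O[Si](C)(C)C(C)(C)C)CC[C@](C)(O[Si](CC)(CC)CC)C#C[Si](C(C)C)(C(C)C)C(C)C | intermediate
14 | C1-methylated enone (C1 quaternary; methyl trans to isopropenyl, C2 chain cis) | CC(=C)[C@H]1CC=C(C)C(=O)[C@@]1(C)[C@@H](O[Si](C)(C)C(C)(C)C)CC[C@](C)(O[Si](CC)(CC)CC)C#C[Si](C(C)C)(C(C)C)C(C)C | intermediate
15 | 11,12-epoxy ketone of 14 (epoxide cis to the C1 methyl, trans to isopropenyl) | CC(=C)[C@H]1C[C@@H]2O[C@]2(C)C(=O)[C@@]1(C)[C@@H](O[Si](C)(C)C(C)(C)C)CC[C@](C)(O[Si](CC)(CC)CC)C#C[Si](C(C)C)(C(C)C)C(C)C | intermediate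
16 | α-methoxy hydroperoxide (C14 bears C(CH3)(OCH3)OOH) | COC(C)(OO)[C@H]1C[C@@H]2O[C@]2(C)C(=O)[C@@]1(C)[C@@H](O[Si](C)(C)C(C)(C)C)CC[C@](C)(O[Si](CC)(CC)CC)C#C[Si](C(C)C)(C(C)C)C(C)C | intermediate
17 | peroxyacetate of 16 | COC(C)(OOC(C)=O)[C@H]1C[C@@H]2O[C@]2(C)C(=O)[C@@]1(C)[C@@H](O[Si](C)(C)C(C)(C)C)CC[C@](C)(O[Si](CC)(CC)CC)C#C[Si](C(C)C)(C(C)C)C(C)C | intermediate
18 | C14 acetate epoxy ketone (acetoxy in place of isopropenyl, retention) | CC(=O)O[C@H]1C[C@@H]2O[C@]2(C)C(=O)[C@@]1(C)[C@@H](O[Si](C)(C)C(C)(C)C)CC[C@](C)(O[Si](CC)(CC)CC)C#C[Si](C(C)C)(C(C)C)C(C)C | intermediate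
19 | C10 hydrazone of 18 | CC(=O)O[C@H]1C[C@@H]2O[C@]2(C)C(=NN)[C@@]1(C)[C@@H](O[Si](C)(C)C(C)(C)C)CC[C@](C)(O[Si](CC)(CC)CC)C#C[Si](C(C)C)(C(C)C)C(C)C | intermediate
20 | allylic alcohol (C10=C11; C12 hydroxyl cis to the C1 methyl) | CC(=O)O[C@H]1C[C@H](O)C(C)=C[C@@]1(C)[C@@H](O[Si](C)(C)C(C)(C)C)CC[C@](C)(O[Si](CC)(CC)CC)C#C[Si](C(C)C)(C(C)C)C(C)C | intermediate
21 | C12 vinyl ether of 20 | CC(=O)O[C@H]1C[C@H](OC=C)C(C)=C[C@@]1(C)[C@@H](O[Si](C)(C)C(C)(C)C)CC[C@](C)(O[Si](CC)(CC)CC)C#C[Si](C(C)C)(C(C)C)C(C)C | intermediate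
22 | aldehyde (C10 bears CH2CHO, C9 and C8, cis to the C1 methyl; C11=C12) | CC(=O)O[C@H]1CC=C(C)[C@H](CC=O)[C@@]1(C)[C@@H](O[Si](C)(C)C(C)(C)C)CC[C@](C)(O[Si](CC)(CC)CC)C#C[Si](C(C)C)(C(C)C)C(C)C | intermediate
23 | iodoalkyne aldehyde (C7–I) | CC(=O)O[C@H]1CC=C(C)[C@H](CC=O)[C@@]1(C)[C@@H](O[Si](C)(C)C(C)(C)C)CC[C@](C)(O[Si](CC)(CC)CC)C#CI | intermediate
24 | alkynylchromium dichloride derived from 23 | CC(=O)O[C@H]1CC=C(C)[C@H](CC=O)[C@@]1(C)[C@@H](O[Si](C)(C)C(C)(C)C)CC[C@](C)(O[Si](CC)(CC)CC)C#C[Cr](Cl)Cl | intermediate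
25 | ten-membered propargylic alcohol (C8 carbinol, both epimers; C6≡C7) | CC(=O)O[C@H]1CC=C(C)[C@@H]2CC(O)C#C[C@@](C)(O[Si](CC)(CC)CC)CC[C@H](O[Si](C)(C)C(C)(C)C)[C@@]12C | intermediate
26 | ten-membered ynone (C8 ketone, C6≡C7) | CC(=O)O[C@H]1CC=C(C)[C@@H]2CC(=O)C#C[C@@](C)(O[Si](CC)(CC)CC)CC[C@H](O[Si](C)(C)C(C)(C)C)[C@@]12C | intermediate
27 | 2-(tributylstannyl)enone (tin on C7; C5 and C8 cis) | CC(=O)O[C@H]1CC=C(C)[C@@H]2CC(=O)/C([Sn](CCCC)(CCCC)CCCC)=C\[C@@](C)(O[Si](CC)(CC)CC)CC[C@H](O[Si](C)(C)C(C)(C)C)[C@@]12C | intermediate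
28 | ten-membered (E)-2-iodoenone (iodine on C7; C5 and C8 cis) | CC(=O)O[C@H]1CC=C(C)[C@@H]2CC(=O)/C(I)=C\[C@@](C)(O[Si](CC)(CC)CC)CC[C@H](O[Si](C)(C)C(C)(C)C)[C@@]12C | intermediate
29 | 2-(diethoxyphosphoryl)propanoic acid | CCOP(=O)(OCC)C(C)C(O)=O | starting material
30 | enol ester phosphonate (C7–O–C(=O)CH(CH3)P(O)(OEt)2; C8 ketone) | CC(=O)O[C@H]1CC=C(C)[C@@H]2CC(=O)/C(OC(=O)C(C)P(=O)(OCC)OCC)=C\[C@@](C)(O[Si](CC)(CC)CC)CC[C@H](O[Si](C)(C)C(C)(C)C)[C@@]12C | intermediate
31 | dienyl butenolide, C5 triethylsilyl and C2 tert-butyldimethylsilyl ether | CC(=O)O[C@H]1CC=C(C)[C@@H]2CC3=C(C)C(=O)O/C3=C/[C@@](C)(O[Si](CC)(CC)CC)CC[C@H](O[Si](C)(C)C(C)(C)C)[C@@]12C | intermediate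
32 | C2,C5-diol (deisovaleryl target) | CC(=O)O[C@H]1CC=C(C)[C@@H]2CC3=C(C)C(=O)O/C3=C/[C@@](C)(O)CC[C@H](O)[C@@]12C | intermediate
33 | CNP0208239.1, (1S,2S,5S,10S,14S)-14-acetoxy-5-hydroxy-2-(3-methylbutanoyloxy) dienyl butenolide | CC(=O)O[C@H]1CC=C(C)[C@@H]2CC3=C(C)C(=O)O/C3=C/[C@@](C)(O)CC[C@H](OC(=O)CC(C)C)[C@@]12C | target

**Step count and risks**

Total steps: 20. Longest linear sequence: 20 (steps 1–5 from geraniol, then steps 6–20); the carvone branch is 15 steps.

Steps most likely to fail:

1. Step 18 (proposed new method). The copper-mediated C–O coupling may stall at the hindered alkenyl iodide, or protodeiodination and base-induced decomposition of the iodoenone may outrun it. Fallback with known reactions, from ynone 26 back to 31: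
   - Double conjugate reduction of 26 with [(Ph3P)CuH]6 in the presence of Me3SiCl gives the C7=C8 trimethylsilyl enol ether F1.
   - N-bromosuccinimide converts it into the C7 α-bromo ketone F2.
   - The potassium salt of 29 displaces the bromide in DMF, and DBU/LiCl then closes the ring by intramolecular Horner–Wadsworth–Emmons olefination (the established one-pot bromoketone-to-butenolide sequence), giving the C7–H butenolide F3.
   - t-BuMe2SiOTf/Et3N gives the 2-silyloxyfuran F4, which N-bromosuccinimide brominates at C7 to the γ-bromobutenolide F5.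
   - DBU eliminates HBr towards C6 and, under these equilibrating conditions, should give the ring-cis alkylidene butenolide 31.

2. Step 15. Intermolecular oligomerisation or reduction of the iodoalkyne may compete with closure of the ten-membered ring. Fallback from aldehyde 22 to ynone 26, replacing steps 14 to 16:
   - NaClO2/NaH2PO4/2-methylbut-2-ene (Pinnick oxidation) gives the carboxylic acid F6.
   - AgF in MeCN followed by aqueous acid removes the alkyne silyl group to give the terminal alkyne acid F7.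
   - 1-Chloro-N,N,2-trimethylprop-1-en-1-amine gives the acid chloride F8.
   - Slow addition of F8 to PdCl2(PPh3)2/CuI/Et3N in toluene closes the ring by an intramolecular acyl Sonogashira coupling and gives 26 directly.

3. Step 6. Simple diastereoselection of the lithium aldol at C2 may be poor, and the hindered enolisation of step 8 may be slow or accompanied by β-elimination. Fallback from aldol adduct 11 (any C2 epimer ratio) to 14, with C2 set by reagent control:
   - Dess–Martin oxidation gives the 2-acylcarvone (β-diketone) F9.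
   - K2CO3/MeI in acetone methylates C1 anti to the isopropenyl group to give the quaternary diketone F10.
   - Corey–Bakshi–Shibata reduction of the less hindered side-chain ketone with catecholborane and (R)-1-methyl-3,3-diphenyltetrahydro-1H,3H-pyrrolo[1,2-c][1,3,2]oxazaborole gives the (S)-C2 alcohol F11.
   - t-BuMe2SiOTf/2,6-lutidine returns to 14.

Further compounds
F1 | step 18 | C7=C8 trimethylsilyl enol ether of the saturated ten-membered ketone | CC(=O)O[C@H]1CC=C(C)[C@@H]2CC(O[Si](C)(C)C)=CC[C@@](C)(O[Si](CC)(CC)CC)CC[C@H](O[Si](C)(C)C(C)(C)C)[C@@]12C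
F2 | step 18 | C7 α-bromo C8 ketone (C7 epimers) | CC(=O)O[C@H]1CC=C(C)[C@@H]2CC(=O)C(Br)C[C@@](C)(O[Si](CC)(CC)CC)CC[C@H](O[Si](C)(C)C(C)(C)C)[C@@]12C
F3 | step 18 | C7–H butenolide (6,7-dihydro analogue of 31) | CC(=O)O[C@H]1CC=C(C)[C@@H]2CC3=C(C)C(=O)OC3C[C@@](C)(O[Si](CC)(CC)CC)CC[C@H](O[Si](C)(C)C(C)(C)C)[C@@]12C
F4 | step 18 | 2-(tert-butyldimethylsilyloxy)furan of F3 | CC(=O)O[C@H]1CC=C(C)[C@@H]2Cc3c(C)c(O[Si](C)(C)C(C)(C)C)oc3C[C@@](C)(O[Si](CC)(CC)CC)CC[C@H](O[Si](C)(C)C(C)(C)C)[C@@]12C
F5 | step 18 | C7 γ-bromobutenolide | CC(=O)O[C@H]1CC=C(C)[C@@H]2CC3=C(C)C(=O)OC3(Br)C[C@@](C)(O[Si](CC)(CC)CC)CC[C@H](O[Si](C)(C)C(C)(C)C)[C@@]12C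
F6 | step 15 | C8 carboxylic acid of 22 | CC(=O)O[C@H]1CC=C(C)[C@H](CC(O)=O)[C@@]1(C)[C@@H](O[Si](C)(C)C(C)(C)C)CC[C@](C)(O[Si](CC)(CC)CC)C#C[Si](C(C)C)(C(C)C)C(C)C
F7 | step 15 | terminal alkyne acid | CC(=O)O[C@H]1CC=C(C)[C@H](CC(O)=O)[C@@]1(C)[C@@H](O[Si](C)(C)C(C)(C)C)CC[C@](C)(O[Si](CC)(CC)CC)C#C
F8 | step 15 | terminal alkyne acid chloride | CC(=O)O[C@H]1CC=C(C)[C@H](CC(Cl)=O)[C@@]1(C)[C@@H](O[Si](C)(C)C(C)(C)C)CC[C@](C)(O[Si](CC)(CC)CC)C#C
F9 | step 6 | 2-acylcarvone β-diketone (C1 epimerisable) | CC(=C)[C@H]1CC=C(C)C(=O)C1C(=O)CC[C@](C)(O[Si](CC)(CC)CC)C#C[Si](C(C)C)(C(C)C)C(C)C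
F10 | step 6 | C1-methylated β-diketone (methyl trans to isopropenyl) | CC(=C)[C@H]1CC=C(C)C(=O)[C@@]1(C)C(=O)CC[C@](C)(O[Si](CC)(CC)CC)C#C[Si](C(C)C)(C(C)C)C(C)C
F11 | step 6 | (S)-C2 alcohol (desilyl 14) | CC(=C)[C@H]1CC=C(C)C(=O)[C@@]1(C)[C@@H](O)CC[C@](C)(O[Si](CC)(CC)CC)C#C[Si](C(C)C)(C(C)C)C(C)C
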